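**Plan**

1. Locants (carotenoid style): ring A is the cyclohexane C1–C6 (C1 gem-dimethyl, C3 carbinol, C5 methyl and oxygen), ring B is the 2,5-dihydrofuran O–C5–C6=C7–C8, and the chain runs C9 to C15 and C15' to C8' (aldehyde).
2. Last cut: the C10–C11 σ-bond. It lies between the E-C9=C10 and E-C11=C12 alkenes, so both ends can be made as configurationally fixed E-alkenyl partners (C10–I on the 14-carbon bicyclic half, C11–boronate on the 16-carbon hexaenal half) and joined with retention, leaving the C8 allylic ether of ring B, the free C3–OH and the aldehyde untouched.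
3. Bicyclic half: cut O–C8 (5-endo closure of the C5-hydroxy C6=C7=C8 allene), then take the allene back to the C5,C6-epoxide of a C7≡C8 enyne (anti-SN2' hydride), then cut C6–C7 (acetylide addition to the C6 ketone, dehydration). Hexaenal half: C11=C12, C11'=C12' and C9'=C10' are cut back to the symmetrical C10 trienedial.
4. Forward: ring A from ketoisophorone, then enyne, epoxide, allene, closure of ring B; the boronate chain is grown from the dial by three olefinations; the two finished, unprotected halves are joined in the last step. The C3 silyl ether (steps 3 to 8) is the only protecting group.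
5. Stereochemistry: C3 from asymmetric transfer hydrogenation; C5 from hydroxyl-directed epoxidation (cis to C3–OH); C8 by centre-to-axis-to-centre transfer (epoxide, allene, dihydrofuran); E-alkenes from an E-iodoalkenol, E-selective olefinations and a stereoretentive coupling.

Key step: step 15

Remark: the target is read as (3R,5R,8R) in the locants above, that is, C3–OH cis to the C5–O bond on ring A and H-8 cis to the C5 methyl on ring B.

**Route**

Step 1
Reactants: 1 ketoisophorone (2,6,6-trimethylcyclohex-2-ene-1,4-dione)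
Product: 2 (4R)-4-hydroxy-2,6,6-trimethylcyclohex-2-en-1-one
Conditions: RuCl[(R,R)-TsDPEN](p-cymene) (1 mol %), i-PrOH, 25 °C
Reagents that add atoms: none
Why: Noyori-type asymmetric transfer hydrogenation reduces only the enone carbonyl that becomes C3 (the other carbonyl, the future C6, is shielded by the quaternary C1 and the C5 methyl), and the CH/π contact of the arene ligand with the enone should place hydride on the face that gives the (R)-alcohol with the (R,R)-ligand, the antipodal ligand being available if the sense proves opposite.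

Step 2
Reactants: 2 (4R)-4-hydroxy-2,6,6-trimethylcyclohex-2-en-1-one
Product: 3 (4S)-4-hydroxy-2,2,6-trimethylcyclohexan-1-one (C6 epimer mixture; the descriptor changes only through the priority rules)
Conditions: H2 (3 bar), Raney Ni, MeOH, 25 °C
Reagents that add atoms: none
Why: Heterogeneous hydrogenation of the enone C4=C5 bond does not touch the C3 carbinol centre; C5 arises as an epimer mixture, which is of no consequence because C5 becomes sp2 again in step 7.

Step 3
Reactants: 3 (4S)-4-hydroxy-2,2,6-trimethylcyclohexan-1-one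
Product: 4 (4S)-4-[(tert-butyldimethylsilyl)oxy]-2,2,6-trimethylcyclohexan-1-one (C6 epimer mixture)
Conditions: TBSCl, imidazole, DMF, 25 °C
Reagents that add atoms: tert-butyldimethylsilyl chloride, CC(C)(C)[Si](C)(C)Cl
Why: Standard silyl ether formation at the secondary C3 hydroxyl, which would otherwise quench the acetylide in step 6 and be phosphorylated in step 7.

Step 4
Reactants: 5 (2E)-3-iodo-2-methylprop-2-en-1-ol
Product: 6 (2E)-3-iodo-2-methylprop-2-enal
Conditions: MnO2, CH2Cl2, 25 °C; used as a solution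
Reagents that add atoms: none
Why: MnO2 oxidation of a primary allylic alcohol to the enal is selective for the allylic position and has no effect on the C–I bond or the E geometry.

Step 5
Reactants: 6 (2E)-3-iodo-2-methylprop-2-enal
Product: 7 (3E)-4-iodo-3-methylbut-3-en-1-yne
Conditions: Me3SiCHN2, n-BuLi, THF, −78 °C; then 6, −78 to 25 °C; H2O
Reagents that add atoms: (trimethylsilyl)diazomethane, C[Si](C)(C)C=[N+]=[N-]
Why: Colvin rearrangement (one-carbon homologation of an aldehyde to a terminal alkyne): 1,2-addition of the lithiated diazo reagent, Peterson-type loss of silanolate and N2, and 1,2-hydrogen shift of the alkylidene carbene give the enyne, the added carbon being C7; n-BuLi is consumed before the alkenyl iodide enters the flask.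

Step 6
Reactants: 7 (3E)-4-iodo-3-methylbut-3-en-1-yne; 4 (4S)-4-[(tert-butyldimethylsilyl)oxy]-2,2,6-trimethylcyclohexan-1-one
Product: 9 (4S)-4-[(tert-butyldimethylsilyl)oxy]-1-[(3E)-4-iodo-3-methylbut-3-en-1-yn-1-yl]-2,2,6-trimethylcyclohexan-1-ol (diastereomer mixture at C1 and C6), via lithium acetylide 8 (not isolated)
Conditions: LDA, THF, −78 °C; then 4, −78 to 0 °C; H2O
Reagents that add atoms: none
Why: Acetylide addition to a ketone: deprotonation of the alkyne C–H by LDA at −78 °C is much faster than any attack on the alkenyl iodide, and the small acetylide should add to the hindered C6 carbonyl on the equatorial side (the axial C1 methyl blocks the axial path), which forms the C6–C7 bond and places the hydroxyl axial and anti to H-5; the C5 and C6 centres need no control because both become sp2 in step 7.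

Step 7
Reactants: 9 (4S)-4-[(tert-butyldimethylsilyl)oxy]-1-[(3E)-4-iodo-3-methylbut-3-en-1-yn-1-yl]-2,2,6-trimethylcyclohexan-1-ol
Product: 10 tert-butyl({(1S)-4-[(3E)-4-iodo-3-methylbut-3-en-1-yn-1-yl]-3,5,5-trimethylcyclohex-3-en-1-yl}oxy)dimethylsilane
Conditions: POCl3, pyridine, 90 °C
Reagents that add atoms: none
Why: POCl3–pyridine dehydration (E2 of the tertiary dichlorophosphate): C1 is quaternary, so elimination can only take H-5 and should give the tetrasubstituted C5=C6 alkene in conjugation with the alkyne.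

Step 8
Reactants: 10 tert-butyl({(1S)-4-[(3E)-4-iodo-3-methylbut-3-en-1-yn-1-yl]-3,5,5-trimethylcyclohex-3-en-1-yl}oxy)dimethylsilane
Product: 11 (1S)-4-[(3E)-4-iodo-3-methylbut-3-en-1-yn-1-yl]-3,5,5-trimethylcyclohex-3-en-1-ol
Conditions: Bu4NF, THF, 25 °C
Reagents that add atoms: none
Why: Fluoride-mediated silyl ether cleavage frees the homoallylic C3 hydroxyl that has to direct the epoxidation.

Step 9
Reactants: 11 (1S)-4-[(3E)-4-iodo-3-methylbut-3-en-1-yn-1-yl]-3,5,5-trimethylcyclohex-3-en-1-ol
Product: 12 (1R,3R,6R)-6-[(3E)-4-iodo-3-methylbut-3-en-1-yn-1-yl]-1,5,5-trimethyl-7-oxabicyclo[4.1.0]heptan-3-ol (epoxide cis to the hydroxyl)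
Conditions: VO(acac)2 (5 mol %), t-BuOOH, toluene, 25 °C
Reagents that add atoms: tert-butyl hydroperoxide, CC(C)(C)OO
Why: Hydroxyl-directed epoxidation of a cyclic homoallylic alcohol: the vanadium tert-butylperoxo species bound to the C3 alkoxide delivers oxygen to the C5=C6 bond on the face of the hydroxyl, which sets C5 (R) and C6 cis to C3–OH, while the alkenyl iodide and the alkyne carry no directing group and should stay untouched.

Step 10
Reactants: 12 (1R,3R,6R)-6-[(3E)-4-iodo-3-methylbut-3-en-1-yn-1-yl]-1,5,5-trimethyl-7-oxabicyclo[4.1.0]heptan-3-ol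
Product: 14 (1R,3R)-6-[(3E)-4-iodo-3-methylbuta-1,3-dien-1-ylidene]-1,5,5-trimethylcyclohexane-1,3-diol with the (aS) allene axis, via bis-silyl ether 13 (not isolated)
Conditions: (IPr)CuCl (5 mol %), NaOt-Bu (10 mol %), (EtO)2MeSiH, toluene, 0 to 25 °C; then Bu4NF, THF
Reagents that add atoms: none
Why: Copper hydride SN2' reduction of a propargylic oxirane: hydride is delivered to C8 anti to the breaking C6–O bond, as in organocopper SN2' substitutions, so the C5/C6 centres are translated into the C6=C7=C8 allene axis with H-8 on the face opposite to the former epoxide oxygen; the silyl ethers that form during turnover with the silane are cleaved by fluoride in the same flask.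

Step 11
Reactants: 14 (1R,3R)-6-[(3E)-4-iodo-3-methylbuta-1,3-dien-1-ylidene]-1,5,5-trimethylcyclohexane-1,3-diol, (aS)
Product: 15 (2R,6R,7aR)-2-[(1E)-1-iodoprop-1-en-2-yl]-4,4,7a-trimethyl-2,4,5,6,7,7a-hexahydro-1-benzofuran-6-ol
Conditions: AuCl3 (5 mol %), THF, 25 °C, dark
Reagents that add atoms: none
Why: Gold-catalysed 5-endo cycloisomerisation of an α-hydroxyallene to a 2,5-dihydrofuran (ring B): the C5 hydroxyl attacks C8 of the gold-bound C7=C8 bond in the plane of C5–C6–C7, the two substituents at C8 keep their sides, and the allene axis should therefore be transferred to the C8 centre with H-8 cis to the C5 methyl (8R) before protodeauration at C7.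

Step 12
Reactants: 16 (2E,4E,6E)-2,7-dimethylocta-2,4,6-trienedial
Product: 17 (2E,4E,6E,8E)-2,7-dimethyl-9-(4,4,5,5-tetramethyl-1,3,2-dioxaborolan-2-yl)nona-2,4,6,8-tetraenal
Conditions: Cl2CHBpin, CrCl2, LiI, THF, 25 °C; 16 in threefold excess, recovered
Reagents that add atoms: 2-(dichloromethyl)-4,4,5,5-tetramethyl-1,3,2-dioxaborolane, ClC(Cl)B1OC(C)(C)C(C)(C)O1
Why: Boron variant of the Takai olefination: the geminal dichromium reagent formed from Cl2CHBpin and CrCl2 adds to one formyl group and eliminates to the E-alkenylboronate (C11=C12), and the excess of the symmetrical dialdehyde holds back the second olefination.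

Step 13
Reactants: 17 (2E,4E,6E,8E)-2,7-dimethyl-9-(4,4,5,5-tetramethyl-1,3,2-dioxaborolan-2-yl)nona-2,4,6,8-tetraenal
Product: 19 (2E,4E,6E,8E,10E)-4,9-dimethyl-11-(4,4,5,5-tetramethyl-1,3,2-dioxaborolan-2-yl)undeca-2,4,6,8,10-pentaenal, via dioxolane acetal 18 (not isolated)
Conditions: (1,3-dioxolan-2-ylmethyl)triphenylphosphonium bromide, KOt-Bu, THF, 0 to 25 °C; then 1 M HCl, THF, 25 °C
Reagents that add atoms: (1,3-dioxolan-2-ylmethyl)triphenylphosphonium bromide, [Br-].C1COC(O1)C[P+](c1ccccc1)(c1ccccc1)c1ccccc1; water, O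
Why: Wittig two-carbon homologation with the dioxolanylmethyl ylide followed by acid hydrolysis of the acetal, in which the acid should also equilibrate the new α,β-double bond (C11'=C12') to the E-enal; the pinacol boronate tolerates the ylide and dilute acid.

Step 14
Reactants: 19 (2E,4E,6E,8E,10E)-4,9-dimethyl-11-(4,4,5,5-tetramethyl-1,3,2-dioxaborolan-2-yl)undeca-2,4,6,8,10-pentaenal
Product: 20 (2E,4E,6E,8E,10E,12E)-2,6,11-trimethyl-13-(4,4,5,5-tetramethyl-1,3,2-dioxaborolan-2-yl)trideca-2,4,6,8,10,12-hexaenal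
Conditions: Ph3P=C(CH3)CHO, toluene, 70 °C, dark
Reagents that add atoms: 2-(triphenylphosphoranylidene)propanal, CC(C=O)=P(c1ccccc1)(c1ccccc1)c1ccccc1
Why: Wittig reaction with a stabilised formyl ylide: the unbranched enal should give the E-2-methylenal (C9'=C10') under product-stability control, and the reaction stops there because the α-branched product aldehyde is far less reactive toward the ylide.

Step 15
Reactants: 15 (2R,6R,7aR)-2-[(1E)-1-iodoprop-1-en-2-yl]-4,4,7a-trimethyl-2,4,5,6,7,7a-hexahydro-1-benzofuran-6-ol; 20 (2E,4E,6E,8E,10E,12E)-2,6,11-trimethyl-13-(4,4,5,5-tetramethyl-1,3,2-dioxaborolan-2-yl)trideca-2,4,6,8,10,12-hexaenal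
Product: 21 (2E,4E,6E,8E,10E,12E,14E)-15-[(2R,6R,7aR)-6-hydroxy-4,4,7a-trimethyl-2,4,5,6,7,7a-hexahydro-1-benzofuran-2-yl]-2,6,11-trimethylhexadeca-2,4,6,8,10,12,14-heptaenal
Conditions: Pd(PPh3)4 (10 mol %), TlOEt, THF–H2O (3:1), 25 °C, degassed, dark
Reagents that add atoms: none
Why: Suzuki–Miyaura alkenyl–alkenyl coupling: zerovalent palladium inserts into the C10–I bond with retention, the thallium base turns the C11 pinacol boronate into its ate complex and removes iodide as TlI so that transmetalation is fast at room temperature, and reductive elimination forms the C10–C11 σ-bond. The closest known reaction type is the thallium-accelerated Suzuki coupling of an (E)-2-methylalkenyl iodide with a polyenyl boronate, used to finish sensitive polyenes. No ring is closed and no stereocentre is formed; both partners react with retention of alkene geometry, so the E-C9=C10 and E-C11=C12 bonds should pass from 15 and 20 into 21 unchanged. The step needs chemoselectivity for the C–I bond beside the free C3 hydroxyl, the doubly allylic C8–O ether of ring B and the C8' aldehyde: palladium stays σ-bound at C10, an alkyl allyl ether is not ionised by zerovalent palladium at room temperature, and the boronate is inert toward the aldehyde. Because the 14-carbon and 16-carbon halves are joined last, the acid-labile ring B never meets the acidic hydrolysis of step 13 and the heptaenal never meets hydride, gold or peroxide.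

**Compound list**

1 | 2,6,6-trimethylcyclohex-2-ene-1,4-dione (ketoisophorone) | CC1=CC(=O)CC(C)(C)C1=O | starting material
2 | (4R)-4-hydroxy-2,6,6-trimethylcyclohex-2-en-1-one | O=C1C(C)(C)C[C@@H](O)C=C1C | intermediate
3 | (4S)-4-hydroxy-2,2,6-trimethylcyclohexan-1-one (C6 epimer mixture) | O=C1C(C)(C)C[C@@H](O)CC1C | intermediate
4 | (4S)-4-[(tert-butyldimethylsilyl)oxy]-2,2,6-trimethylcyclohexan-1-one (C6 epimer mixture) | O=C1C(C)(C)C[C@@H](O[Si](C)(C)C(C)(C)C)CC1C | intermediate
5 | (2E)-3-iodo-2-methylprop-2-en-1-ol | OC/C(C)=C/I | starting material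
6 | (2E)-3-iodo-2-methylprop-2-enal | O=C/C(C)=C/I | intermediate
7 | (3E)-4-iodo-3-methylbut-3-en-1-yne | C#C/C(C)=C/I | intermediate
8 | lithium (3E)-4-iodo-3-methylbut-3-en-1-yn-1-ide | [Li]C#C/C(C)=C/I | intermediate
9 | (4S)-4-[(tert-butyldimethylsilyl)oxy]-1-[(3E)-4-iodo-3-methylbut-3-en-1-yn-1-yl]-2,2,6-trimethylcyclohexan-1-ol (diastereomer mixture at C1 and C6) | OC1(C#C/C(C)=C/I)C(C)(C)C[C@@H](O[Si](C)(C)C(C)(C)C)CC1C | intermediate
10 | tert-butyl({(1S)-4-[(3E)-4-iodo-3-methylbut-3-en-1-yn-1-yl]-3,5,5-trimethylcyclohex-3-en-1-yl}oxy)dimethylsilane | I/C=C(C)/C#CC1=C(C)C[C@H](O[Si](C)(C)C(C)(C)C)CC1(C)C | intermediate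
11 | (1S)-4-[(3E)-4-iodo-3-methylbut-3-en-1-yn-1-yl]-3,5,5-trimethylcyclohex-3-en-1-ol | I/C=C(C)/C#CC1=C(C)C[C@H](O)CC1(C)C | intermediate
12 | (1R,3R,6R)-6-[(3E)-4-iodo-3-methylbut-3-en-1-yn-1-yl]-1,5,5-trimethyl-7-oxabicyclo[4.1.0]heptan-3-ol | I/C=C(C)/C#C[C@@]12O[C@]1(C)C[C@H](O)CC2(C)C | intermediate
13 | bis(diethoxymethylsilyl) ether of the (aS)-allenediol 14 | [H]C(/C(C)=C/I)=[C@@]=C1C(C)(C)C[C@@H](O[Si](C)(OCC)OCC)C[C@@]1(C)O[Si](C)(OCC)OCC | intermediate
14 | (1R,3R)-6-[(3E)-4-iodo-3-methylbuta-1,3-dien-1-ylidene]-1,5,5-trimethylcyclohexane-1,3-diol, (aS) allene axis (H-8 on the face opposite to the C5 oxygen of the epoxide it came from) | [H]C(/C(C)=C/I)=[C@@]=C1C(C)(C)C[C@@H](O)C[C@@]1(C)O | intermediate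
15 | (2R,6R,7aR)-2-[(1E)-1-iodoprop-1-en-2-yl]-4,4,7a-trimethyl-2,4,5,6,7,7a-hexahydro-1-benzofuran-6-ol | I/C=C(\C)[C@H]1C=C2C(C)(C)C[C@@H](O)C[C@@]2(C)O1 | intermediate
16 | (2E,4E,6E)-2,7-dimethylocta-2,4,6-trienedial | O=C/C(C)=C/C=C/C=C(C)/C=O | starting material
17 | (2E,4E,6E,8E)-2,7-dimethyl-9-(4,4,5,5-tetramethyl-1,3,2-dioxaborolan-2-yl)nona-2,4,6,8-tetraenal | O=C/C(C)=C/C=C/C=C(C)/C=C/B1OC(C)(C)C(C)(C)O1 | intermediate
18 | 2-[(3E,5E,7E,9E)-3,8-dimethyl-10-(4,4,5,5-tetramethyl-1,3,2-dioxaborolan-2-yl)deca-1,3,5,7,9-pentaen-1-yl]-1,3-dioxolane (1E/1Z mixture) | O1CCOC1C=C/C(C)=C/C=C/C=C(C)/C=C/B1OC(C)(C)C(C)(C)O1 | intermediate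
19 | (2E,4E,6E,8E,10E)-4,9-dimethyl-11-(4,4,5,5-tetramethyl-1,3,2-dioxaborolan-2-yl)undeca-2,4,6,8,10-pentaenal | O=C/C=C/C(C)=C/C=C/C=C(C)/C=C/B1OC(C)(C)C(C)(C)O1 | intermediate
20 | (2E,4E,6E,8E,10E,12E)-2,6,11-trimethyl-13-(4,4,5,5-tetramethyl-1,3,2-dioxaborolan-2-yl)trideca-2,4,6,8,10,12-hexaenal | C\C(C=O)=C/C=C/C(C)=C/C=C/C=C(C)/C=C/B1OC(C)(C)C(C)(C)O1 | intermediate
21 | (2E,4E,6E,8E,10E,12E,14E)-15-[(2R,6R,7aR)-6-hydroxy-4,4,7a-trimethyl-2,4,5,6,7,7a-hexahydro-1-benzofuran-2-yl]-2,6,11-trimethylhexadeca-2,4,6,8,10,12,14-heptaenal | C\C(C=O)=C/C=C/C(C)=C/C=C/C=C(C)/C=C/C=C(\C)[C@H]1C=C2C(C)(C)C[C@@H](O)C[C@@]2(C)O1 | target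

**Step count and risks**

Total steps: 15. Longest linear sequence: 10 steps (steps 1, 2, 3, 6, 7, 8, 9, 10, 11, 15).

Steps most likely to fail:

1. Step 10. What may go wrong: reductive loss of the alkenyl iodide by the copper hydride, or incomplete anti delivery that erodes the allene axis. Fallback, from 12 back to 15: reduction of 12 with i-Bu2AlH (CH2Cl2, −78 to 0 °C) opens the alkynyl epoxide by aluminium-bound, syn-SN2' hydride delivery without touching the C–I bond and should give the axis-epimeric allenediol F1. Cyclisation with AuCl3 in THF then gives the C8-epimeric dihydrofuran F2. A trace of camphorsulfonic acid in CHCl3 ionises the doubly allylic C8–O bond of F2 reversibly and equilibrates C8; chromatographic separation with recycling of F2 returns the route at 15.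

2. Step 9. What may go wrong: poor facial selectivity or no conversion, because oxygen delivery needs the axial C3–OH conformer (1,3-diaxial to a C1 methyl) and the enyne alkene is electron-poor. Fallback, from 11 back to 12: acylation of 11 with Boc2O and DMAP gives the tert-butyl carbonate F3. Treatment with IBr (toluene, −80 °C) triggers iodocarbonate cyclisation, in which the carbonate oxygen tethered at C3 attacks C5 on its own face while iodine adds to C6 on the other face, to give the bicyclic iodocarbonate F4. K2CO3 in MeOH cleaves the carbonate, and the C5 alkoxide displaces the anti iodide to close the epoxide cis to C3–OH, which is 12.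

3. Step 15. What may go wrong: slow transmetalation of the electron-poor formyl-polyenyl boronate with competing protodeboronation, or base-induced isomerisation and decomposition of the heptaenal. Fallback, from 15 and 16 back to 21, is a base-free Stille coupling. Stannylation of 15 with Me3SnSnMe3 and Pd(PPh3)4 (THF, 60 °C) gives the alkenylstannane F5. Takai olefination of 16 in excess (CHI3, CrCl2, THF, 0 °C) gives the iodotetraenal F6. The dioxolanylmethyl Wittig reaction of step 13 gives the dioxolane acetal F7, hydrolysed with 1 M HCl to the iodopentaenal F8, and the Wittig reaction of step 14 gives the iodohexaenal F9. Coupling of F5 with F9 (Pd2(dba)3, AsPh3, NMP, 25 °C, dark) forms the C10–C11 bond with retention at both alkenes and gives 21.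

**Further compounds**

F1 | step 10 | (1R,3R)-6-[(3E)-4-iodo-3-methylbuta-1,3-dien-1-ylidene]-1,5,5-trimethylcyclohexane-1,3-diol, (aR) allene axis | [H]C(/C(C)=C/I)=[C@]=C1C(C)(C)C[C@@H](O)C[C@@]1(C)O
F2 | step 10 | (2S,6R,7aR)-2-[(1E)-1-iodoprop-1-en-2-yl]-4,4,7a-trimethyl-2,4,5,6,7,7a-hexahydro-1-benzofuran-6-ol | I/C=C(\C)[C@@H]1C=C2C(C)(C)C[C@@H](O)C[C@@]2(C)O1
F3 | step 9 | tert-butyl (1S)-4-[(3E)-4-iodo-3-methylbut-3-en-1-yn-1-yl]-3,5,5-trimethylcyclohex-3-en-1-yl carbonate | I/C=C(C)/C#CC1=C(C)C[C@H](OC(=O)OC(C)(C)C)CC1(C)C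
F4 | step 9 | (1R,5R,6S)-6-iodo-6-[(3E)-4-iodo-3-methylbut-3-en-1-yn-1-yl]-5,7,7-trimethyl-2,4-dioxabicyclo[3.3.1]nonan-3-one | O=C1O[C@H]2C[C@@](C)(O1)[C@@](I)(C#C/C(C)=C/I)C(C)(C)C2
F5 | step 15 | (2R,6R,7aR)-4,4,7a-trimethyl-2-[(1E)-1-(trimethylstannyl)prop-1-en-2-yl]-2,4,5,6,7,7a-hexahydro-1-benzofuran-6-ol | C[Sn](C)(C)/C=C(\C)[C@H]1C=C2C(C)(C)C[C@@H](O)C[C@@]2(C)O1
F6 | step 15 | (2E,4E,6E,8E)-9-iodo-2,7-dimethylnona-2,4,6,8-tetraenal | O=C/C(C)=C/C=C/C=C(C)/C=C/I
F7 | step 15 | 2-[(3E,5E,7E,9E)-10-iodo-3,8-dimethyldeca-1,3,5,7,9-pentaen-1-yl]-1,3-dioxolane (1E/1Z mixture) | O1CCOC1C=C/C(C)=C/C=C/C=C(C)/C=C/I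
F8 | step 15 | (2E,4E,6E,8E,10E)-11-iodo-4,9-dimethylundeca-2,4,6,8,10-pentaenal | O=C/C=C/C(C)=C/C=C/C=C(C)/C=C/I
F9 | step 15 | (2E,4E,6E,8E,10E,12E)-13-iodo-2,6,11-trimethyltrideca-2,4,6,8,10,12-hexaenal | C\C(C=O)=C/C=C/C(C)=C/C=C/C=C(C)/C=C/I
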